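Assumption: stipulin has no stereocentre and is achiral, so "single enantiomer" does not apply. The only stereochemical element is the E geometry of Cα=Cβ, which is set in step 2 and carried unchanged to the end.

Locants: ring A is C1'–C6' (carbonyl at C1'). Ring B is C1–C6 (enone at C1). Cα and Cβ are the enone carbons.

## Analysis of the target

- Stipulin (11, C25H28O4) is an open-chain chalcone. Ring A bears the carbonyl at C1', hydroxyls at C2' and C4', and a prenyl group at C5'. Ring B bears the enone at C1, a hydroxyl at C4 and a prenyl group at C3.
- There is no ring to close and no stereocentre. The E double bond Cα=Cβ is the only stereochemical element and is also the thermodynamic geometry.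
- The plan rests on a six-atom array that occurs twice: O4–C4–C3–CH2–CH=CMe2 in ring B and O4'–C4'–C5'–CH2–CH=CMe2 in ring A. In both rings the oxygen stands para to the three-carbon bridge. This array is the retron of an aromatic Claisen rearrangement.
- The third oxygen, O2', is different in kind. It is locked in a hydrogen bond to C=O, which lowers its nucleophilicity and biases the π bonds of ring A.
- Each o-prenylphenol closes to a 2,2-dimethylchroman with acid. The 2'-hydroxy enone closes to a flavanone by oxa-Michael addition. The trisubstituted alkenes exclude oxidants, radicals and hydrogenation late in the route.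
- The C15 skeleton is trivial. The difficulty is to place two prenyl groups on carbon rather than oxygen, at C3 and C5' and not at C3' (the carbon between O2' and O4'), without a long protecting group sequence that ends in acid.

## Retrosynthetic reasoning

**11 ⇒ 10.** Only three O–Si bonds are cut. The forward reaction is a near-neutral solvolysis, the only unmasking of the route, and it avoids both the acid that closes chromans and the base that closes the flavanone.

**10 ⇒ 7 (through 9 and 8), the key disconnection.** The bonds C3–CH2 and C5'–CH2 are cut together, and each allyl unit is reconnected through its other terminus to the neighbouring oxygen (O4, O4').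

- These are the only two bonds of 11 whose regiochemistry is hard to control. Moving them onto oxygen turns a problem of C-regiochemistry on two rings into one of O-chemoselectivity, which the molecule solves by itself.
- Precursor 7 is a constitutional isomer of 11 and carries no C-prenyl group.
- The forward step must shift both allyl units with inversion, choose C5' over C3' in ring A, and avoid loss of the tertiary allyl groups.
- Silylation of O2' in the same flask (8) breaks the chelate and steers the shift. The keto forms drawn as 9 aromatise and are capped as 10.

**7 ⇒ 6 + 3.** Two O–C(tertiary) bonds are cut. Substitution at a tertiary carbon is not open to an SN2 process, so the forward reaction uses a π-allyl palladium species generated from 3, attacked at its substituted end. O4 and O4' are the acidic, free phenols. O2' is chelated and stays out, so no protecting group is needed to distinguish three hydroxyls.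

**6 ⇒ 4 + 5.** Cα=Cβ is cut. The aldol condensation is placed at the start, when nothing sensitive is present, and it sets the E geometry. Both partners are commodity phenols.

**3 ⇒ 1 (through 2).** One O–C(acyl) bond is cut. The allyl donor comes from the cheap tertiary alcohol 1 in one operation on a side branch.

## Alternatives that were turned down

**Alternative 1:** the textbook route.
- Disconnection: Cα=Cβ as the last skeletal bond, with both prenyl groups already on carbon.
- Forward key step: Claisen–Schmidt condensation of ketone A1 with aldehyde A2 to the bis-acetal A3, then acidic removal of the acetals to give 11.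
- Reasons for rejection:
  - The aldol bond is the easiest bond of the molecule, so the key step solves nothing.
  - The regioselective C-prenylation must be solved twice, on two separate rings, each with its own protection.
  - The last step exposes two o-prenylphenols and a 2'-hydroxy enone to acid, the conditions under which chroman and flavanone closure occur.
  - The step count is about twice that of the chosen route.

**Alternative 2:**
- Disconnection: C(=O)–Cα, with polarity reversal at the carbonyl carbon.
- Forward key step: rhodium(I)-catalysed, 2'-OH-chelation-assisted hydroacylation of alkyne A5 with salicylaldehyde A4, giving 11 directly without protecting groups.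
- Reasons for rejection:
  - A4 and A5 each already hold a C-prenyl group, so the real problem is only pushed back into two separate syntheses.
  - Insertion of an aryl acetylene into the Rh–H bond has no structural element here that enforces the linear mode. The branched mode gives a 1,1-disubstituted enone that cannot be corrected.
  - A rhodium hydride in the presence of two allylic arenes invites migration of the prenyl double bonds into conjugation.

**Alternative 3:**
- Disconnection: C1'–C(=O) and C(=O)–Cα together.
- Forward key step: three-component carbonylative Heck coupling of iodide A6, styrene A7 and a C1 carbonyl source to A8, then acidic deprotection to 11.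
- Reasons for rejection:
  - The electron-rich, ortho-oxygenated iodide favours direct, non-carbonylative Heck coupling over acyl transfer.
  - Free phenols would intercept the acyl palladium species as esters. All three must therefore be masked, and the route again ends in acid.
  - A6 and A7 are no simpler than the aldol partners of Alternative 1. Three components are joined, but the two hard bonds are not addressed.

Key step: step 4

## Route

Step 1
Reactants: 1 2-methylbut-3-en-2-ol
Product: 3 tert-butyl (2-methylbut-3-en-2-yl) carbonate, via lithium alkoxide 2 (not isolated)
Conditions: n-BuLi (1.05 equiv), THF, −78 → 0 °C; Boc2O (1.1 equiv), 0 °C → rt; H2O quench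
Reagents that add atoms: di-tert-butyl dicarbonate, CC(C)(C)OC(=O)OC(=O)OC(C)(C)C; n-butyllithium, [Li]CCCC (lithium of 2 only)
Why: Deprotonation of the tertiary allylic alcohol gives alkoxide 2, which is O-acylated by the dicarbonate with loss of tert-butyl carbonate; the hindered mixed carbonate should survive aqueous work-up and distillation.

Step 2
Reactants: 4 2',4'-dihydroxyacetophenone; 5 4-hydroxybenzaldehyde
Product: 6 isoliquiritigenin [(E)-2',4',4-trihydroxychalcone]
Conditions: KOH (50% aq, excess), EtOH, 0 °C → rt; then cold 1 M HCl to pH 5
Reagents that add atoms: none
Why: Claisen–Schmidt condensation (crossed aldol, E1cB loss of water): 5 has no α-hydrogen and 4 is the only enolisable partner, so only one cross product is possible. The fully conjugated E enone is the thermodynamic product, which sets the only stereochemical element of 11, and nothing sensitive is on board yet.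

Step 3
Reactants: 6 isoliquiritigenin; 3 tert-butyl (2-methylbut-3-en-2-yl) carbonate (2.4 equiv)
Product: 7 (E)-2'-hydroxy-4,4'-bis(2-methylbut-3-en-2-yloxy)chalcone
Conditions: Pd(PPh3)4 (5 mol %), THF, 0–5 °C
Reagents that add atoms: none
Why: Tsuji–Trost type decarboxylative O-allylation: Pd(0) ionises 3 to an η3-1,1-dimethylallyl complex and an alkoxide base that deprotonates the two acidic phenols, and under kinetic control at low temperature phenoxides attack the more substituted allyl terminus, a reaction type well known for electron-poor phenols such as 7-hydroxycoumarins. The chelated, less acidic 2'-OH should stay free, so the three oxygens are told apart without a protecting group.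

Step 4
Reactants: 7 (E)-2'-hydroxy-4,4'-bis(2-methylbut-3-en-2-yloxy)chalcone
Product: 10 stipulin tris(trimethylsilyl) ether, via 2'-O-trimethylsilyl ether 8 (not isolated), via bis-dienone 9 (not isolated)
Conditions: BSA (8 equiv), mesitylene, 80 °C; then 165 °C, sealed tube, Ar; volatiles removed in vacuo
Reagents that add atoms: N,O-bis(trimethylsilyl)acetamide (BSA), CC(=N[Si](C)(C)C)O[Si](C)(C)C
Why: Warm BSA, the reagent that silylates even chelated flavonoid hydroxyls for gas chromatography, should first convert 7 into 8, since 7 has no enolisable C–H and the tertiary allyl ethers are still inert at 80 °C. At 165 °C each Ar–O–CMe2–CH=CH2 unit undergoes a concerted suprafacial [3,3] aromatic Claisen shift through a six-membered transition state in which the terminal CH2 bonds to the ortho carbon with allyl inversion, so each 1,1-dimethylallyl ether emerges as a 3,3-dimethylallyl (prenyl) group; the two shifts are independent, and 9 is drawn as their sum. The dienone units of 9 aromatise irreversibly and BSA caps the new phenols, which shuts off chroman closure, flavanone closure and any return path. The closest known reaction type is the thermal ortho-Claisen rearrangement of aryl 1,1-dimethylallyl ethers, which is also known on chalcone allyl ethers and with in situ silyl trapping of the phenol. No ring is closed and no stereocentre remains, because the two sp3 carbons of 9 are erased on aromatisation and the E enone takes no part. In ring B the two ortho carbons C3 and C5 are equivalent, so only one product can form. In ring A the step needs C5' over C3', and three features of 8 work in that direction: the chelate that gives the C3'–C4' bond its high double-bond character in 7 is gone, the OSiMe3 group is pushed by the cinnamoyl group towards C3'–H into the space the folding allyl chain would need, and a meta donor directs an aryl allyl ether to the ortho carbon para to itself, which is C5'. The gem-dimethyl group lowers the barrier relative to a plain allyl ether, and the non-polar, acid-free medium disfavours ionisation of the tertiary C–O bonds.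

Step 5
Reactants: 10 stipulin tris(trimethylsilyl) ether
Product: 11 stipulin
Conditions: MeOH, citric acid (10 mol %), 0 °C → rt
Reagents that add atoms: none
Why: Aryl trimethylsilyl ethers undergo solvolysis in methanol with a trace of weak acid. Citric acid is too weak to protonate the trisubstituted alkenes or to drive oxa-Michael closure, and the E enone is untouched.

## Compound list

1 | 2-methylbut-3-en-2-ol | C=CC(C)(C)O | starting material
2 | lithium 2-methylbut-3-en-2-olate (formed in situ) | [Li+].[O-]C(C)(C)C=C | intermediate
3 | tert-butyl (2-methylbut-3-en-2-yl) carbonate | C=CC(C)(C)OC(=O)OC(C)(C)C | intermediate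
4 | 2',4'-dihydroxyacetophenone | CC(=O)c1ccc(O)cc1O | starting material
5 | 4-hydroxybenzaldehyde | O=Cc1ccc(O)cc1 | starting material
6 | isoliquiritigenin, (E)-2',4',4-trihydroxychalcone | Oc1ccc(/C=C/C(=O)c2ccc(O)cc2O)cc1 | intermediate
7 | (E)-2'-hydroxy-4,4'-bis(2-methylbut-3-en-2-yloxy)chalcone | C=CC(C)(C)Oc1ccc(/C=C/C(=O)c2ccc(OC(C)(C)C=C)cc2O)cc1 | intermediate
8 | 2'-O-trimethylsilyl ether of 7 (formed in situ) | C=CC(C)(C)Oc1ccc(/C=C/C(=O)c2ccc(OC(C)(C)C=C)cc2O[Si](C)(C)C)cc1 | intermediate
9 | bis-dienone, the keto form after both [3,3] shifts (formed in situ; two transient sp3 carbons, unassigned) | CC(C)=CCC1C=C(/C=C/C(=O)C2=CC(CC=C(C)C)C(=O)C=C2O[Si](C)(C)C)C=CC1=O | intermediate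
10 | stipulin tris(trimethylsilyl) ether | CC(C)=CCc1cc(/C=C/C(=O)c2cc(CC=C(C)C)c(O[Si](C)(C)C)cc2O[Si](C)(C)C)ccc1O[Si](C)(C)C | intermediate
11 | stipulin, (E)-2',4',4-trihydroxy-3,5'-diprenylchalcone | CC(C)=CCc1cc(/C=C/C(=O)c2cc(CC=C(C)C)c(O)cc2O)ccc1O | target

## Step count and least certain steps

Total: 5 steps. The longest linear sequence is 4 steps (4/5 → 6 → 7 → 10 → 11). The branch 1 → 3 → 7 → 10 → 11 is equally long.

**Step 4 (key step).**
- The most likely failure is incomplete regiocontrol in ring A. Part of the allyl unit may migrate to the carbon between O2' and O4', because the steric and electronic bias of a trimethylsilyloxy group is real but not absolute. Any ring A that enters the hot phase unsilylated is directed to the wrong carbon by the chelate.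
- The second failure is loss of a tertiary allyl unit by ionisation or elimination before the shift, since both aryloxy groups are good leaving groups.
- The fallback fixes the positions by halogen rather than by a transition-state preference. It sets out from 6 and comes back at 11. Twofold electrophilic bromination (NBS, 2 equiv, MeCN, −20 → 0 °C) should attack the less hindered ortho carbon of each free phenol and give 3,5'-dibromoisoliquiritigenin F1. Silylation (TBSCl, imidazole, DMF) gives the tris(tert-butyldimethylsilyl) ether F2. A twofold Stille coupling with tributyl(3-methylbut-2-en-1-yl)stannane (Pd(PPh3)4, LiCl, DMF, 100 °C) gives stipulin tris(tert-butyldimethylsilyl) ether F3. Buffered fluoride (TBAF, AcOH, THF, 0 °C) then releases 11.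

**Step 3.**
- The most likely failure is re-ionisation of the first-formed tertiary ethers by Pd(0), which lets them drift to the thermodynamically preferred linear O-prenyl ethers. Stalling after one alkylation is the second risk.
- The fallback replaces π-allyl chemistry by copper-catalysed propargylic substitution followed by semi-reduction. It sets out from 6 and comes back at 7. 3-Chloro-3-methylbut-1-yne with CuCl2 (cat.) and DBU in MeCN at 0 °C should give the bis(1,1-dimethylpropargyl) ether F4. Hydrogenation over Lindlar catalyst with quinoline in EtOAc, stopped after two equivalents of hydrogen, reduces the two terminal alkynes in preference to the conjugated enone and gives 7.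

**Step 2.**
- The most likely failure is a sluggish condensation. In strong base the aldehyde is present as a phenolate, a vinylogous carboxylate of low electrophilicity, and the ketone carries two negative charges. Disproportionation of the aldehyde and closure to the flavanone on acidification can then compete.
- Compound 6 is also an article of commerce.
- The fallback removes the free para phenols before the C=C bond is made. It sets out from 4 and 5 and comes back at 7, bypassing 6. Each phenol is O-alkylated with 3 under the conditions of step 3, to give 2'-hydroxy-4'-(2-methylbut-3-en-2-yloxy)acetophenone F5 and 4-(2-methylbut-3-en-2-yloxy)benzaldehyde F6. Their Claisen–Schmidt condensation (KOH, EtOH, rt), now with a normal aldehyde and only one chelated phenol, gives 7.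

## Further compounds

F1 | step 4 | (E)-3,5'-dibromo-2',4',4-trihydroxychalcone | Oc1ccc(/C=C/C(=O)c2cc(Br)c(O)cc2O)cc1Br
F2 | step 4 | tris(tert-butyldimethylsilyl) ether of F1 | CC(C)(C)[Si](C)(C)Oc1ccc(/C=C/C(=O)c2cc(Br)c(O[Si](C)(C)C(C)(C)C)cc2O[Si](C)(C)C(C)(C)C)cc1Br
F3 | step 4 | stipulin tris(tert-butyldimethylsilyl) ether | CC(C)=CCc1cc(/C=C/C(=O)c2cc(CC=C(C)C)c(O[Si](C)(C)C(C)(C)C)cc2O[Si](C)(C)C(C)(C)C)ccc1O[Si](C)(C)C(C)(C)C
F4 | step 3 | (E)-2'-hydroxy-4,4'-bis(2-methylbut-3-yn-2-yloxy)chalcone | C#CC(C)(C)Oc1ccc(/C=C/C(=O)c2ccc(OC(C)(C)C#C)cc2O)cc1
F5 | step 2 | 2'-hydroxy-4'-(2-methylbut-3-en-2-yloxy)acetophenone | CC(=O)c1ccc(OC(C)(C)C=C)cc1O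
F6 | step 2 | 4-(2-methylbut-3-en-2-yloxy)benzaldehyde | C=CC(C)(C)Oc1ccc(C=O)cc1
A1 | alternative 1 | 2'-hydroxy-4'-(methoxymethoxy)-5'-prenylacetophenone | CC(=O)c1cc(CC=C(C)C)c(OCOC)cc1O
A2 | alternative 1 | 4-(methoxymethoxy)-3-prenylbenzaldehyde | O=Cc1ccc(OCOC)c(CC=C(C)C)c1
A3 | alternative 1 | stipulin 4,4'-bis(methoxymethyl) ether | CC(C)=CCc1cc(/C=C/C(=O)c2cc(CC=C(C)C)c(OCOC)cc2O)ccc1OCOC
A4 | alternative 2 | 2,4-dihydroxy-5-prenylbenzaldehyde | O=Cc1cc(CC=C(C)C)c(O)cc1O
A5 | alternative 2 | 4-ethynyl-2-prenylphenol | C#Cc1ccc(O)c(CC=C(C)C)c1
A6 | alternative 3 | 1-iodo-2,4-bis(methoxymethoxy)-5-prenylbenzene | COCOc1cc(OCOC)c(CC=C(C)C)cc1I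
A7 | alternative 3 | 4-(methoxymethoxy)-3-prenylstyrene | C=Cc1ccc(OCOC)c(CC=C(C)C)c1
A8 | alternative 3 | stipulin tris(methoxymethyl) ether | CC(C)=CCc1cc(/C=C/C(=O)c2cc(CC=C(C)C)c(OCOC)cc2OCOC)ccc1OCOC
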